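The route rests on disconnecting the O1–C8a aryl ether bond of the pyran ring (ring B). In kumbicin C the free C6 hydroxyl of the benzene ring (ring A) sits para to C8a. A precursor phenol that still carries hydrogen at C8a can therefore be oxidised by two electrons and captured at that carbon by a tertiary alcohol held on C4a through a (Z)-alkene. One operation forges the C–O bond, closes ring B and returns the phenol. The precursor is a pentasubstituted benzene carrying hydroxyl, methoxy, two N-Boc-indol-3-yl groups and a (Z)-3-hydroxy-3-methylbutenyl arm, assembled from 2-bromoisovanillin by bromination, Z-olefination, methyl addition and twofold Suzuki coupling.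

Key step: step 6

Remark: ring atoms are given in the chromene numbering of the target (O1, C2–C4, C4a, C5–C8, C8a) unless a step says otherwise. In the twofold steps 5 and 7 the two sites react one after the other, and the mono-intermediate listed is the one expected first (step 5: the less hindered bromide ortho to methoxy; step 7: either carbamate, one is drawn).

Step 1
Reactants: 1 2-bromo-3-hydroxy-4-methoxybenzaldehyde
Product: 2 3-acetoxy-2-bromo-4-methoxybenzaldehyde
Conditions: Ac2O, pyridine, DMAP (cat.), CH2Cl2, 0 °C → rt
Reagents that add atoms: acetic anhydride, CC(=O)OC(C)=O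
Why: Acylation of the phenol (nucleophilic catalysis by DMAP) masks the strongly para-directing hydroxyl so that methoxy governs the next step, and the acetate is later removed in passing by the Grignard reagent of step 4.

Step 2
Reactants: 2 3-acetoxy-2-bromo-4-methoxybenzaldehyde
Product: 3 3-acetoxy-2,5-dibromo-4-methoxybenzaldehyde
Conditions: Br2 (1.2 equiv), NaOAc, Fe powder (cat.), AcOH, rt → 45 °C
Reagents that add atoms: bromine, BrBr
Why: Electrophilic aromatic bromination should go to C5 (benzaldehyde numbering), the only position that is ortho to the methoxy donor, para to the C2 bromine and meta to the formyl group, whereas C6 is ortho to the formyl group and is supported only by the weakly donating acetoxy group.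

Step 3
Reactants: 3 3-acetoxy-2,5-dibromo-4-methoxybenzaldehyde; 4 methyl bis(2,2,2-trifluoroethyl)phosphonoacetate (1.2 equiv)
Product: 5 methyl (Z)-3-(3-acetoxy-2,5-dibromo-4-methoxyphenyl)prop-2-enoate
Conditions: KN(SiMe3)2 (1.15 equiv), 18-crown-6, THF, −78 °C; aq. NH4Cl
Reagents that add atoms: none
Why: Still–Gennari variant of the Horner–Wadsworth–Emmons olefination: the trifluoroethyl phosphonate anion with a dissociated potassium counter-ion adds irreversibly and the syn adduct eliminates quickly, so the (Z)-enoate should form under kinetic control, while the aryl acetate and the aryl bromides are inert at −78 °C.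

Step 4
Reactants: 5 methyl (Z)-3-(3-acetoxy-2,5-dibromo-4-methoxyphenyl)prop-2-enoate
Product: 8 3,6-dibromo-5-[(Z)-3-hydroxy-3-methylbut-1-en-1-yl]-2-methoxyphenol, via deacetylated Z-enoate 6 (not isolated), via Z-enone 7 (not isolated)
Conditions: MeMgBr (6 equiv), THF, −20 °C → rt; aq. NH4Cl
Reagents that add atoms: methylmagnesium bromide, C[Mg]Br
Why: Twofold Grignard addition to the methyl ester through enone 7 gives the tertiary allylic alcohol, the aryl acetate is cleaved by the excess reagent in the same flask, MeMgBr does not exchange with aryl bromides, and nothing in the medium can isomerise the (Z)-alkene.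

Step 5
Reactants: 8 3,6-dibromo-5-[(Z)-3-hydroxy-3-methylbut-1-en-1-yl]-2-methoxyphenol; 9 N-Boc-indole-3-boronic acid pinacol ester (2.6 equiv)
Product: 11 3,6-bis(1-Boc-indol-3-yl)-5-[(Z)-3-hydroxy-3-methylbut-1-en-1-yl]-2-methoxyphenol, via monocoupled bromide 10 (not isolated)
Conditions: Pd(OAc)2 (5 mol %), SPhos (10 mol %), K3PO4 (4 equiv), toluene/H2O, 80 °C
Reagents that add atoms: none
Why: Twofold Suzuki–Miyaura coupling: the bulky, electron-rich biarylphosphine lets zerovalent palladium insert into the doubly ortho-substituted bromide next to the phenoxide, and aqueous K3PO4 at moderate temperature should spare the N-Boc groups, the tertiary alcohol and the (Z)-alkene.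

Step 6
Reactants: 11 3,6-bis(1-Boc-indol-3-yl)-5-[(Z)-3-hydroxy-3-methylbut-1-en-1-yl]-2-methoxyphenol
Product: 13 N,N'-di-Boc kumbicin C, via para-alkoxy dienone 12 (not isolated)
Conditions: PhI(OAc)2 (1.05 equiv, added slowly), CH2Cl2/HFIP (4:1), −20 → 0 °C
Reagents that add atoms: none
Why: Proposed new method: ligand exchange of the phenol on trivalent iodine, then loss of iodobenzene and acetate in the ionising fluoroalcohol, should give a phenoxonium ion stabilised by the C7 methoxy group, whose para carbon C8a (bearing H) is attacked by the tertiary hydroxyl to give dienone 12, which tautomerises to the aromatic chromen-6-ol 13. The closest known reaction type is the PhI(OAc)2 or anodic oxidative dearomatisation of para-unsubstituted phenols with oxygen nucleophiles (quinone monoketal and para-quinol ether formation); what is new is stopping after a single intramolecular exchange of C–H for C–O. Ring B closes as a six-membered ring by attack of the carbinol oxygen on the cationic para terminus C8a, a 6-exo-trig closure if the C8=C8a π bond of the oxocarbenium form is taken as the acceptor, with the (Z)-alkene holding oxygen and C8a within bonding distance. No stereocentre remains, because the sp3 centre at C8a of 12 is erased on tautomerisation. The step needs para (C8a) over ortho (C5) attack and oxidation of the phenol alone: C8a is unhindered and its adduct aromatises irreversibly, whereas the C5 adduct would be a crowded quaternary dienone that cannot aromatise, and the N-Boc groups keep the indoles above the phenol in oxidation potential. Slow addition of one equivalent of oxidant at low temperature, in a medium whose hydrogen bonding makes acetate a poor nucleophile, should limit further oxidation of the more electron-rich product.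

Step 7
Reactants: 13 N,N'-di-Boc kumbicin C
Product: 15 kumbicin C, via mono-Boc chromenol 14 (not isolated)
Conditions: K2CO3 (3 equiv), MeOH/THF (degassed, argon), 50 °C; aq. NH4Cl
Reagents that add atoms: none
Why: Base-mediated methanolysis of the two indole N-carbamates, which are activated because indolide is a good leaving group, should leave the aryl ethers, the phenol and the chromene double bond untouched, with air excluded because the phenoxide of this hydroquinone monoether is easily oxidised and K2CO3 acting only as mediator.

Compound list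

1 | 2-bromo-3-hydroxy-4-methoxybenzaldehyde (2-bromoisovanillin) | COc1ccc(C=O)c(Br)c1O | starting material
2 | 3-acetoxy-2-bromo-4-methoxybenzaldehyde | COc1ccc(C=O)c(Br)c1OC(C)=O | intermediate
3 | 3-acetoxy-2,5-dibromo-4-methoxybenzaldehyde | COc1c(Br)cc(C=O)c(Br)c1OC(C)=O | intermediate
4 | methyl bis(2,2,2-trifluoroethyl)phosphonoacetate | COC(=O)CP(=O)(OCC(F)(F)F)OCC(F)(F)F | starting material
5 | methyl (Z)-3-(3-acetoxy-2,5-dibromo-4-methoxyphenyl)prop-2-enoate | COC(=O)/C=C\c1cc(Br)c(OC)c(OC(C)=O)c1Br | intermediate
6 | deacetylated Z-enoate: methyl (Z)-3-(2,5-dibromo-3-hydroxy-4-methoxyphenyl)prop-2-enoate (magnesium phenoxide in the flask, not isolated) | COC(=O)/C=C\c1cc(Br)c(OC)c(O)c1Br | intermediate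
7 | Z-enone: (Z)-4-(2,5-dibromo-3-hydroxy-4-methoxyphenyl)but-3-en-2-one (magnesium phenoxide in the flask, not isolated) | CC(=O)/C=C\c1cc(Br)c(OC)c(O)c1Br | intermediate
8 | 3,6-dibromo-5-[(Z)-3-hydroxy-3-methylbut-1-en-1-yl]-2-methoxyphenol | COc1c(O)c(Br)c(/C=C\C(C)(C)O)cc1Br | intermediate
9 | N-Boc-indole-3-boronic acid pinacol ester (tert-butyl 3-(4,4,5,5-tetramethyl-1,3,2-dioxaborolan-2-yl)indole-1-carboxylate) | CC(C)(C)OC(=O)n1cc(B2OC(C)(C)C(C)(C)O2)c2ccccc21 | starting material
10 | monocoupled bromide: tert-butyl 3-{4-bromo-3-hydroxy-5-[(Z)-3-hydroxy-3-methylbut-1-en-1-yl]-2-methoxyphenyl}indole-1-carboxylate (not isolated) | COc1c(O)c(Br)c(/C=C\C(C)(C)O)cc1-c1cn(C(=O)OC(C)(C)C)c2ccccc12 | intermediate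
11 | 3,6-bis(1-Boc-indol-3-yl)-5-[(Z)-3-hydroxy-3-methylbut-1-en-1-yl]-2-methoxyphenol | COc1c(O)c(-c2cn(C(=O)OC(C)(C)C)c3ccccc23)c(/C=C\C(C)(C)O)cc1-c1cn(C(=O)OC(C)(C)C)c2ccccc12 | intermediate
12 | para-alkoxy dienone: 5,8-bis(1-Boc-indol-3-yl)-7-methoxy-2,2-dimethyl-2H-chromen-6(8aH)-one (racemic at C8a, not isolated) | COC1=C(c2cn(C(=O)OC(C)(C)C)c3ccccc23)C2OC(C)(C)C=CC2=C(c2cn(C(=O)OC(C)(C)C)c3ccccc23)C1=O | intermediate
13 | N,N'-di-Boc kumbicin C (di-tert-butyl 3,3'-(6-hydroxy-7-methoxy-2,2-dimethyl-2H-chromene-5,8-diyl)bis(indole-1-carboxylate)) | COc1c(O)c(-c2cn(C(=O)OC(C)(C)C)c3ccccc23)c2c(c1-c1cn(C(=O)OC(C)(C)C)c3ccccc13)OC(C)(C)C=C2 | intermediate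
14 | mono-Boc chromenol: tert-butyl 3-[6-hydroxy-8-(1H-indol-3-yl)-7-methoxy-2,2-dimethyl-2H-chromen-5-yl]indole-1-carboxylate (not isolated) | COc1c(O)c(-c2cn(C(=O)OC(C)(C)C)c3ccccc23)c2c(c1-c1c[nH]c3ccccc13)OC(C)(C)C=C2 | intermediate
15 | kumbicin C (5,8-di(1H-indol-3-yl)-7-methoxy-2,2-dimethyl-2H-chromen-6-ol) | COc1c(O)c(-c2c[nH]c3ccccc23)c2c(c1-c1c[nH]c3ccccc13)OC(C)(C)C=C2 | target

Total step count: 7. Longest linear sequence: 7 steps (1 → 2 → 3 → 5 → 8 → 11 → 13 → 15); 4 and 9 are purchased.

Steps most likely to fail

1. Step 6 (proposed new method). The product is a para-alkoxyphenol that is oxidised more easily than 11, so it may be carried on to quinonoid material. The phenoxonium ion may also be captured at C5 or by acetate, and the tertiary allylic alcohol may ionise in the acidic fluoroalcohol. A dithionite wash should return acetate-trapped over-oxidised material to 13. If the direct closure still fails, the fallback sets out from 11 and uses known reactions only. Teuber oxidation of the para-unsubstituted phenol with Fremy's salt, ON(SO3K)2, in phosphate-buffered aqueous acetone should give 2-methoxy-3,6-bis(1-Boc-indol-3-yl)-5-[(Z)-3-hydroxy-3-methylbut-1-en-1-yl]-1,4-benzoquinone F1. Reduction with Na2S2O4 in EtOAc/water should give 2-methoxy-3,6-bis(1-Boc-indol-3-yl)-5-[(Z)-3-hydroxy-3-methylbut-1-en-1-yl]benzene-1,4-diol F2. Catalytic pyridinium p-toluenesulfonate in CH2Cl2 under argon should then cyclodehydrate the (Z)-ortho-hydroxystyryl carbinol, the new C8a hydroxyl capturing the tertiary allylic cation, and the fallback comes back to the route at 13. In this variant O1 derives from the new phenol and the carbinol oxygen leaves as water.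

2. Step 5. Oxidative addition may be incomplete at the bromide flanked by the phenoxide and the alkenyl arm. The indolylboronate may protodeboronate, the aqueous base may remove Boc, and the carbinol may undergo intramolecular C–O coupling at that bromide. The fallback sets out from 8 and replaces the boronate and aqueous phosphate by a stannane under anhydrous fluoride activation (Stille coupling). The partner is tert-butyl 3-(tributylstannyl)indole-1-carboxylate F3, made from commercial tert-butyl 3-iodoindole-1-carboxylate with (Bu3Sn)2 and Pd(PPh3)4 in toluene. Coupling under Pd(PPh3)4, CuI and CsF in DMF at 60 °C comes back to the route at 11.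

3. Step 2. Substitution may compete at C6 (para to the acetoxy group), or may be sluggish on the deactivated ring and accompanied by acetate loss, after which the free phenol would steer bromine to C6. The fallback sets out from 1 and masks the phenol as a deactivating, acid-stable sulfonate, which leaves methoxy as the only donor and allows strongly acidic bromination. TsCl and Et3N should give 2-bromo-3-formyl-6-methoxyphenyl 4-methylbenzenesulfonate F4. NBS in H2SO4/TFA should give 2,5-dibromo-3-formyl-6-methoxyphenyl 4-methylbenzenesulfonate F5. Still–Gennari olefination with 4 should give methyl (Z)-3-[2,5-dibromo-4-methoxy-3-(tosyloxy)phenyl]prop-2-enoate F6. MeMgBr should give 2,5-dibromo-3-[(Z)-3-hydroxy-3-methylbut-1-en-1-yl]-6-methoxyphenyl 4-methylbenzenesulfonate F7. KOH in aqueous MeOH at 65 °C then cleaves the sulfonate, and the fallback comes back to the route at 8.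

Further compounds

F1 | step 6 | 2-methoxy-3,6-bis(1-Boc-indol-3-yl)-5-[(Z)-3-hydroxy-3-methylbut-1-en-1-yl]-1,4-benzoquinone | COC1=C(c2cn(C(=O)OC(C)(C)C)c3ccccc23)C(=O)C(/C=C\C(C)(C)O)=C(c2cn(C(=O)OC(C)(C)C)c3ccccc23)C1=O
F2 | step 6 | 2-methoxy-3,6-bis(1-Boc-indol-3-yl)-5-[(Z)-3-hydroxy-3-methylbut-1-en-1-yl]benzene-1,4-diol | COc1c(O)c(-c2cn(C(=O)OC(C)(C)C)c3ccccc23)c(/C=C\C(C)(C)O)c(O)c1-c1cn(C(=O)OC(C)(C)C)c2ccccc12
F3 | step 5 | tert-butyl 3-(tributylstannyl)indole-1-carboxylate | CCCC[Sn](CCCC)(CCCC)c1cn(C(=O)OC(C)(C)C)c2ccccc12
F4 | step 2 | 2-bromo-3-formyl-6-methoxyphenyl 4-methylbenzenesulfonate | COc1ccc(C=O)c(Br)c1OS(=O)(=O)c1ccc(C)cc1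
F5 | step 2 | 2,5-dibromo-3-formyl-6-methoxyphenyl 4-methylbenzenesulfonate | COc1c(Br)cc(C=O)c(Br)c1OS(=O)(=O)c1ccc(C)cc1
F6 | step 2 | methyl (Z)-3-[2,5-dibromo-4-methoxy-3-(tosyloxy)phenyl]prop-2-enoate | COC(=O)/C=C\c1cc(Br)c(OC)c(OS(=O)(=O)c2ccc(C)cc2)c1Br
F7 | step 2 | 2,5-dibromo-3-[(Z)-3-hydroxy-3-methylbut-1-en-1-yl]-6-methoxyphenyl 4-methylbenzenesulfonate | COc1c(OS(=O)(=O)c2ccc(C)cc2)c(Br)c(/C=C\C(C)(C)O)cc1Br
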